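**Retrosynthetic overview**
- Ring C (the pyranone) is closed last, by cyclodehydration of the o-hydroxy-1,3-diketone 9 released from MOM ether 8 (C2–O1 bond).
- Key disconnection C3–C4: an acyl anion equivalent (the Breslow intermediate from aldehyde 4 under NHC catalysis) is joined to the CH2Br carbon of phenacyl bromide 5, an enolonium equivalent.
- Aldehyde 4 comes from MOM protection and ortho-formylation of 2,3,4-trimethoxyphenol 1, which fixes the 6,7,8-oxygenation pattern.
- Rings A and B are bought intact; only ring C is built.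

Assumption: the target is achiral (no stereocentre), so no enantiocontrol is needed. Compounds 1 and 5 are taken as catalogue chemicals; if 3 is bought instead, the route is three steps.

**Step 1**
Reactants: 1 2,3,4-trimethoxyphenol
Product: 3 2-hydroxy-3,4,5-trimethoxybenzaldehyde, via salicyl alcohol 2 (not isolated)
Conditions: (CH2O)n (6.75 equiv), MgCl2 (1.5 equiv), Et3N (3.75 equiv), MeCN, reflux, 3 h; then 1 M HCl
Reagents that add atoms: paraformaldehyde (reacts as formaldehyde), C=O
Why: Magnesium-mediated ortho-formylation (Casnati–Skattebøl reaction), in which the chloromagnesium phenoxide of 1 delivers formaldehyde through a six-membered chelate to the only free ortho position to give 2, which a second formaldehyde oxidises by Oppenauer-type hydride transfer to 3; the regiochemistry is unambiguous and no stereocentre is formed.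

**Step 2**
Reactants: 3 2-hydroxy-3,4,5-trimethoxybenzaldehyde
Product: 4 2-(methoxymethoxy)-3,4,5-trimethoxybenzaldehyde
Conditions: NaH (1.2 equiv), DMF, 0 °C, 20 min; MOMCl (1.3 equiv), 0 °C to rt, 2 h
Reagents that add atoms: chloromethyl methyl ether (MOMCl), COCCl
Why: Williamson-type O-alkylation of the sodium phenoxide with the very reactive chloromethyl ether masks the phenol, which would otherwise be O-phenacylated in step 3, as an acetal that the acid of step 4 removes; no stereocentre is formed.

**Step 3**
Reactants: 4 2-(methoxymethoxy)-3,4,5-trimethoxybenzaldehyde; 5 2-bromo-1-(3,4-dimethoxyphenyl)ethan-1-one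
Product: 8 1-(3,4-dimethoxyphenyl)-3-[2-(methoxymethoxy)-3,4,5-trimethoxyphenyl]propane-1,3-dione, via Breslow intermediate 6 (not isolated), via thiazolium adduct 7 (not isolated)
Conditions: 4 (1.5 equiv), 5 (1.0 equiv, added over 4 h by syringe pump), 3-mesityl-5,6,7,8-tetrahydro-4H-cyclohepta[d]thiazol-3-ium perchlorate (15 mol%), Cs2CO3 (2.2 equiv), MeCN, 25 °C, argon; then aq NH4Cl (excess 4 recovered)
Reagents that add atoms: none
Why: Proposed new method: the thiazolylidene adds to aldehyde 4 to give Breslow intermediate 6, an acyl anion equivalent whose enolate is both a strong carbon nucleophile and a one-electron reductant, so it attacks the CH2Br carbon of 5 either by direct SN2 displacement or by electron transfer, bromide loss and ketyl/phenacyl radical recombination, both paths giving adduct 7, which expels the carbene to release 1,3-diketone 8 and so joins two normally electrophilic carbons (an aldehyde carbon and an α-halo ketone carbon); the closest known reaction types are the NHC-catalysed acylation of activated alkyl halides and tosylates and the radical NHC-catalysed acylation with α-bromo carbonyl and fluoroalkyl halides, and no stereocentre survives in 8.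

**Step 4**
Reactants: 8 1-(3,4-dimethoxyphenyl)-3-[2-(methoxymethoxy)-3,4,5-trimethoxyphenyl]propane-1,3-dione
Product: 11 2-(3,4-dimethoxyphenyl)-6,7,8-trimethoxy-4H-chromen-4-one, via diketophenol 9 (not isolated), via cyclic hemiketal 10 (not isolated)
Conditions: conc. HCl (5 equiv), MeOH, 65 °C, 3 h
Reagents that add atoms: none
Why: Acid-catalysed methanolysis of the MOM acetal frees phenol 9, whose hydroxyl adds to the veratroyl carbonyl to give hemiketal 10, and acid-catalysed dehydration then gives the 4-pyranone (the cyclodehydration that ends a Baker–Venkataraman flavone synthesis), while the five aryl methyl ethers are stable to HCl in methanol and the transient stereocentre of 10 is lost on dehydration.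

**Compound list**
1 | 2,3,4-trimethoxyphenol | COc1ccc(O)c(OC)c1OC | starting material
2 | 6-(hydroxymethyl)-2,3,4-trimethoxyphenol (present as its magnesium salt) | COc1cc(CO)c(O)c(OC)c1OC | intermediate
3 | 2-hydroxy-3,4,5-trimethoxybenzaldehyde | COc1cc(C=O)c(O)c(OC)c1OC | intermediate
4 | 2-(methoxymethoxy)-3,4,5-trimethoxybenzaldehyde | COCOc1c(C=O)cc(OC)c(OC)c1OC | intermediate
5 | 2-bromo-1-(3,4-dimethoxyphenyl)ethan-1-one | COc1ccc(C(=O)CBr)cc1OC | starting material
6 | Breslow intermediate, (3-mesityl-5,6,7,8-tetrahydro-4H-cyclohepta[d]thiazol-2(3H)-ylidene)[2-(methoxymethoxy)-3,4,5-trimethoxyphenyl]methanol | COCOc1c(OC)c(OC)c(OC)cc1C(O)=C1SC2=C(CCCCC2)N1c1c(C)cc(C)cc1C | intermediate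
7 | 2-{3-(3,4-dimethoxyphenyl)-1-hydroxy-1-[2-(methoxymethoxy)-3,4,5-trimethoxyphenyl]-3-oxopropyl}-3-mesityl-5,6,7,8-tetrahydro-4H-cyclohepta[d]thiazol-3-ium bromide (racemic) | COCOc1c(OC)c(OC)c(OC)cc1C(O)(CC(=O)c1ccc(OC)c(OC)c1)c1sc2CCCCCc2[n+]1-c1c(C)cc(C)cc1C.[Br-] | intermediate
8 | 1-(3,4-dimethoxyphenyl)-3-[2-(methoxymethoxy)-3,4,5-trimethoxyphenyl]propane-1,3-dione | COCOc1c(OC)c(OC)c(OC)cc1C(=O)CC(=O)c1ccc(OC)c(OC)c1 | intermediate
9 | 1-(3,4-dimethoxyphenyl)-3-(2-hydroxy-3,4,5-trimethoxyphenyl)propane-1,3-dione | COc1ccc(C(=O)CC(=O)c2cc(OC)c(OC)c(OC)c2O)cc1OC | intermediate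
10 | 2-(3,4-dimethoxyphenyl)-2-hydroxy-6,7,8-trimethoxychroman-4-one (racemic) | COc1ccc(C2(O)CC(=O)c3cc(OC)c(OC)c(OC)c3O2)cc1OC | intermediate
11 | 2-(3,4-dimethoxyphenyl)-6,7,8-trimethoxy-4H-chromen-4-one (CNP0388881.0) | COc1ccc(-c2cc(=O)c3cc(OC)c(OC)c(OC)c3o2)cc1OC | target

**Totals**
Total step count: 4. Longest linear sequence: 4 steps (1 → 3 → 4 → 8 → 11); 5 is bought.

**Steps most likely to fail, with fallbacks**

The riskiest is step 3. The free carbene can be alkylated by 5, base can drive a Darzens reaction between 4 and 5, and the enolate of product 8 can be phenacylated a second time. Slow addition of 5 and excess 4 are meant to suppress these. The fallback sets out from 4 and comes back to the route at 11. It keeps the carbene-derived acyl anion but changes the electrophile to an alkynyl cation equivalent, which gives a non-acidic product that cannot be over-alkylated. 4-Ethynyl-1,2-dimethoxybenzene and [hydroxy(tosyloxy)iodo]benzene (CH2Cl2, rt) give [(3,4-dimethoxyphenyl)ethynyl](phenyl)iodonium 4-methylbenzenesulfonate F1. NHC-catalysed C–H alkynylation of 4 with F1 (same thiazolium precatalyst, K2CO3, toluene, 0 °C) gives the ynone 3-(3,4-dimethoxyphenyl)-1-[2-(methoxymethoxy)-3,4,5-trimethoxyphenyl]prop-2-yn-1-one F2. HCl in MeOH then removes the MOM group to give 3-(3,4-dimethoxyphenyl)-1-(2-hydroxy-3,4,5-trimethoxyphenyl)prop-2-yn-1-one F3, which closes by acid-promoted 6-endo oxa-Michael addition to 11.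

Second is step 4. Formaldehyde equivalents released from the MOM group under acid could condense with the nucleophilic diketone or with the electron-rich rings, and acid methanolysis of the diketone (retro-Claisen) could compete. The fallback sets out from 3 and comes back to the route at 9, which is then isolated. It replaces the acid-labile acetal by a group removed under neutral conditions. Benzyl bromide and K2CO3 in DMF convert 3 into 2-(benzyloxy)-3,4,5-trimethoxybenzaldehyde F4. Coupling of F4 with 5 under the conditions of step 3 gives 1-[2-(benzyloxy)-3,4,5-trimethoxyphenyl]-3-(3,4-dimethoxyphenyl)propane-1,3-dione F5. Hydrogenolysis (H2, Pd/C, EtOAc, rt) releases 9 with no formaldehyde source present. Ring C is then closed to 11 with catalytic 4-methylbenzenesulfonic acid monohydrate in toluene at reflux with azeotropic removal of water.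

Third is step 1. The electron-rich phenol may give methoxymethylated or diarylmethane by-products with excess formaldehyde. The fallback sets out from 1 and comes back to the route at 4, bypassing 3. It protects first and then formylates by directed metalation. NaH and MOMCl in DMF give 1,2,3-trimethoxy-4-(methoxymethoxy)benzene F6. Ortho-lithiation (n-BuLi, TMEDA, THF, 0 °C), in which the MOM ether outranks methoxy as directing group, gives [2-(methoxymethoxy)-3,4,5-trimethoxyphenyl]lithium F7. A DMF quench followed by aqueous NH4Cl delivers 4.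

**Further compounds**
F1 | step 3 | [(3,4-dimethoxyphenyl)ethynyl](phenyl)iodonium 4-methylbenzenesulfonate | COc1ccc(C#C[I+]c2ccccc2)cc1OC.Cc1ccc(S(=O)(=O)[O-])cc1
F2 | step 3 | 3-(3,4-dimethoxyphenyl)-1-[2-(methoxymethoxy)-3,4,5-trimethoxyphenyl]prop-2-yn-1-one | COCOc1c(OC)c(OC)c(OC)cc1C(=O)C#Cc1ccc(OC)c(OC)c1
F3 | step 3 | 3-(3,4-dimethoxyphenyl)-1-(2-hydroxy-3,4,5-trimethoxyphenyl)prop-2-yn-1-one | COc1ccc(C#CC(=O)c2cc(OC)c(OC)c(OC)c2O)cc1OC
F4 | step 4 | 2-(benzyloxy)-3,4,5-trimethoxybenzaldehyde | COc1cc(C=O)c(OCc2ccccc2)c(OC)c1OC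
F5 | step 4 | 1-[2-(benzyloxy)-3,4,5-trimethoxyphenyl]-3-(3,4-dimethoxyphenyl)propane-1,3-dione | COc1ccc(C(=O)CC(=O)c2cc(OC)c(OC)c(OC)c2OCc2ccccc2)cc1OC
F6 | step 1 | 1,2,3-trimethoxy-4-(methoxymethoxy)benzene | COCOc1ccc(OC)c(OC)c1OC
F7 | step 1 | [2-(methoxymethoxy)-3,4,5-trimethoxyphenyl]lithium | [Li]c1cc(OC)c(OC)c(OC)c1OCOC
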